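(The numbers in the tables are calculated with constants of no real substance, and the scatter is random.)

What share of the starting material charged is product after 19 h in maple, which is the ash recipe left longer? I reckon that share from the readings and take the two orders from the forecast.

| setting | ash | alder | elm | maple |
|---|---|---|---|---|
| starting material | 120 mM | 60.0 mM | 120 mM | 120 mM |
| partner | 132 mM | 132 mM | 66.0 mM | 132 mM |
| free catalyst | 9.60 mM | 9.60 mM | 9.60 mM | 9.60 mM |
| time |  |  |  | 19 h |

- ash run (time / h: [product] / mM): 1.3: 17.4; 2.5: 24.2; 3.8: 28.3; 5.1: 30.9; 6.3: 31.5; 7.6: 31.8
- alder run (time / h: [product] / mM): 1.3: 9.1; 2.5: 12.3; 3.8: 14.5; 5.1: 16.5; 6.3: 16.9; 7.6: 17.7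
- elm run (time / h: [product] / mM): 1.3: 9.5; 2.5: 12.6; 3.8: 16.3; 5.1: 17.0; 6.3: 16.9; 7.6: 17.5

(scatter of a reading: 0.4 mM)

1. the power of [starting material] that the first rate follows, about the charge of the ash run; measure it at two percent of starting material made into product (one fixed amount of product, the same in the runs compared)
2. the power of [partner] that the first rate follows, about the charge of the ash run; measure it at two percent of starting material made into product
3. product in the maple run at 19 h, as a share of the starting material charged

- Overall: starting material + partner -> product, with free catalyst as catalyst.
- Constant volume, constant temperature.
- "The second partner" is partner.
- An order is taken over about fifteen percent of the charge, up and down.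

1. I follow the ash run at 1.3 h, 3.8 h and 6.3 h, which are equally spaced. Product gains 9.08 % of the charge in the first spell and 2.67 % in the second, so the second spell keeps a fraction 0.294 of the gain before it, as far as these readings show.

2. If that fraction holds, ash has 1.11 % of the charge still to come after 6.3 h. That gives 27.4 %, a reading with the scatter of these points. I call this the stopping share: the fraction of the starting material charged that arrives as product by the end, or the final yield.

3. The second way uses other flasks. Alder has half the starting material of ash, and elm has half the partner. If the final product simply followed each charge, doubling their last readings would give 29.5 % and 29.2 % of the ash charge. Both stand above the stopping share.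

4. The doubling is the way that cheats. By its last reading, ash has drawn 26.5 % of its starting material and 24.1 % of its partner into product. By their last readings, alder has drawn 13.4 % of its partner, and elm has drawn 14.6 % of its starting material. Alder spends a smaller share of its partner than ash, and elm a smaller share of its starting material than ash, so I take doubling to read high and keep the ash figure.

5. From 6.3 h to 19 h there are 5.08 spells, and if the fraction holds, my estimate of what is still to come after 19 h is 0.00221 % of the charge, less than the scatter of 0.333 %. I commit to maple standing at the stopping share at 19 h.

6. The forecast gives 27 %, with a range of 25.5 % to 29 %, and orders of 0.95 in starting material and 0.95 in partner. Its ground for maple is that “both predict that maple, a repeat of ash at longer time, stays on the plateau”.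

The flask gives 27.2 % in maple, with orders of 1.1 in starting material and 1.1 in partner.

    2 free catalyst ⇌ catalyst dimer, settled at all times (503.0 M⁻¹)
    free catalyst + starting material + partner → product + free catalyst (489.6 M⁻² h⁻¹)
    starting material → decomposed substrate (0.2718 h⁻¹)
    partner → lost reagent (0.1447 h⁻¹)

Part of what holds down the stopping share of 27.4 % that I read from ash is a side step: starting material goes to decomposed substrate. Maple without that step gives 47.9 % at 19 h, against 27.2 % with it, a gain of 21 percentage points. In maple at 19 h, 72.8 % of the charge is missing from product, and the step accounts for 28 % of what is missing.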